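(Its constants were set for the occasion.)

Count turnovers. These flasks share one charge and differ in run time.

| flask | starting material | time |
|---|---|---|
| north-west | 0.44 M | 120 min |
| north | 0.44 M | 80 min |
| south | 0.44 M | 180 min |

    starting material ⇌ target + by-product (K1 = 0.38 M, k1 = 3.1 × 10⁻⁴ s⁻¹)
    starting material + target ⇌ idle adduct, settled at all times (K2 = 1.0 L mol⁻¹)
    target → over-reaction product (k3 = 1.4 × 10⁻⁴ s⁻¹)

- percent here means starting material units held: one idle adduct counts as two
- what is said of target includes idle adduct
- in an amount of target, one idle adduct counts as one target
- run time (north-west): 120 min

- which of the two there is more of at the end, north-west (target / over-reaction product)
- which of the two there is more of at the end, north (target / over-reaction product)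
- which of the two there is more of at the end, south (target / over-reaction product)
- how much target is there at the end, in percent of the starting material charged: north-west
- how much target is there at the end, in percent of the starting material charged: north
- how much target is there at the end, in percent of the starting material charged: south

North and south look nearly the same, but south runs longer. So I reckon with k3 times the run time, which gives 0.672 for north and 1.51 for south. Call this the step-3 turnover count.

Here is what it means. Step 3 is first order in target. Hold c(target) level in your head, and c(over-reaction product) ends at the count times that level. The two therefore meet near a count of one. Is a level a fair picture? The forward half-life of starting material by step 1 alone is 37 min, shorter than the 83 min of free target by step 3 alone. So target rises first.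

My call follows. North stands below one, so target leads there. South stands above one, so over-reaction product leads there. North-west counts 1.01, about one. So the count does not separate the two in north-west, and I leave that flask open. My reckoning stops here, since the count gives no yields.

The forecast names target for north-west, target for north and over-reaction product for south. It puts target at 35%, 39% and 28%. It integrates roughly, noting that “the adduct holds a share of target out of step 3”, and it has the overtaking at 135 to 140 min.

The simulation gives target 35.8% in north-west, 40.9% in north and 27.8% in south. Over-reaction product stands at 29.5%, 18.2% and 43.7%.

The two are equal at 136 min, a count of 1.14, and north-west falls short of that. The forecast's integration earns the yields, but the count gives the marks of north and south with one multiplication per flask. South holds 27.8% target against 40.9% in north, and the difference in time is the main reason for that gap. With the loss of target to over-reaction product struck out, south minus north goes from −13 percentage points to 2.7 points, the largest single effect, and the mark of south turns.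

Now take the neighbour with 1.1 M of starting material, run as long as south. Its count is 1.51, above one, so over-reaction product should lead. It ends at 31.1% over-reaction product against 26.2% target.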